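**Assumption:** artelasticin has no stereocentre and no stereogenic double bond (every alkene is a gem-dimethyl prenyl unit), so it is achiral and the route needs no stereocontrol.

Abbreviations: prenyl = 3-methylbut-2-en-1-yl; allyl = prop-2-en-1-yl.

## Retrosynthetic overview

1. Artelasticin 19 ⇐ tetra-O-allyl flavone 18 by Pd(0) deallylation (no acid, so the three prenyl groups cannot close to chromans).
2. 18 ⇐ 2-prenyl-1,3-diketone 16 by cyclodehydration; 16 ⇐ 1,3-diketone 15 + prenyl bromide (C-alkylation installs the C3 prenyl).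
3. Key C–C bond (flavone C2–C3): 15 ⇐ intermolecular crossed Claisen condensation of the enolate of A-ring acetophenone 7 with B-ring aroyl chloride 13.
4. 7 ⇐ phloroacetophenone 1 (double C-prenylation, then bis-O-allylation); 13 ⇐ 2,4-dihydroxybenzoic acid 8.
5. Ring order: both benzene rings are bought; the pyranone ring is the only ring made, in step 8.

## Route

Step 1
Reactants: 1 2,4,6-trihydroxyacetophenone; 2 prenyl bromide
Product: 4 1-[2,4,6-trihydroxy-3,5-diprenylphenyl]ethanone, via monoprenyl ketone 3 (not isolated)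
Conditions: 2 (2.1 equiv), 10% aq KOH, 0 °C → rt, 3 h; then 1 M HCl to pH 4 at 0 °C; chromatography
Reagents that add atoms: prenyl bromide (2), CC(C)=CCBr
Why: Friedel–Crafts-type C-alkylation of the ambident phloroglucinol phenoxide, where water favours attack through the two free ring carbons; expect about 30% after separation from mono- and tri-alkylated material, and no stereocentre is formed.

Step 2
Reactants: 4 1-[2,4,6-trihydroxy-3,5-diprenylphenyl]ethanone; 5 allyl bromide
Product: 7 1-[4,6-bis(allyloxy)-2-hydroxy-3,5-diprenylphenyl]ethanone, via 4-O-allyl ether 6 (not isolated)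
Conditions: 5 (2.2 equiv), K2CO3 (2.5 equiv), acetone, reflux, 6 h
Reagents that add atoms: allyl bromide (5), C=CCBr
Why: Williamson etherification takes the acidic para-OH and then one ortho-OH, while the last ortho-OH is held in a hydrogen bond to the ketone and stays free for the later ring closure.

Step 3
Reactants: 8 2,4-dihydroxybenzoic acid; 5 allyl bromide
Product: 11 allyl 2,4-bis(allyloxy)benzoate, via allyl dihydroxybenzoate 9 (not isolated), via allyl 4-allyloxysalicylate 10 (not isolated)
Conditions: 5 (3.6 equiv), K2CO3 (4 equiv), DMF, 60 °C, 12 h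
Reagents that add atoms: allyl bromide (5), C=CCBr
Why: Exhaustive Williamson alkylation of the carboxylate and both phenols, with DMF and heat forcing the hydrogen-bonded 2-OH to react.

Step 4
Reactants: 11 allyl 2,4-bis(allyloxy)benzoate
Product: 12 2,4-bis(allyloxy)benzoic acid
Conditions: 2 M aq NaOH, MeOH/THF, 60 °C, 3 h; then 1 M HCl to pH 2
Reagents that add atoms: sodium hydroxide, [Na+].[OH-]
Why: Saponification cleaves only the ester, since aryl allyl ethers are inert to aqueous hydroxide.

Step 5
Reactants: 12 2,4-bis(allyloxy)benzoic acid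
Product: 13 2,4-bis(allyloxy)benzoyl chloride
Conditions: (COCl)2 (1.5 equiv), DMF (cat.), CH2Cl2, 0 °C → rt, 2 h; evaporate, use crude
Reagents that add atoms: oxalyl chloride, O=C(Cl)C(=O)Cl
Why: Vilsmeier-catalysed acid chloride formation is clean for alkoxybenzoic acids and leaves the allyl ethers untouched.

Step 6
Reactants: 7 1-[4,6-bis(allyloxy)-2-hydroxy-3,5-diprenylphenyl]ethanone; 13 2,4-bis(allyloxy)benzoyl chloride
Product: 15 1-[4,6-bis(allyloxy)-2-hydroxy-3,5-diprenylphenyl]-3-[2,4-bis(allyloxy)phenyl]propane-1,3-dione, via dilithium enolate 14 (not isolated)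
Conditions: LiHMDS (3.2 equiv), THF, −78 → −10 °C, 1 h; then 13 (1.05 equiv), −78 °C → rt, 3 h; cold 1 M HCl work-up
Reagents that add atoms: none
Why: Crossed Claisen condensation in which the lithium enolate of the methyl ketone (phenol parked as its lithium phenoxide) is C-acylated by the aroyl chloride, and the third equivalent of base deprotonates the new 1,3-diketone, which stops a second acylation.

Step 7
Reactants: 15 1-[4,6-bis(allyloxy)-2-hydroxy-3,5-diprenylphenyl]-3-[2,4-bis(allyloxy)phenyl]propane-1,3-dione; 2 prenyl bromide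
Product: 16 1-[4,6-bis(allyloxy)-2-hydroxy-3,5-diprenylphenyl]-3-[2,4-bis(allyloxy)phenyl]-2-prenylpropane-1,3-dione (racemic)
Conditions: 2 (1.1 equiv), K2CO3 (1.5 equiv), acetone, rt → 40 °C, 12 h
Reagents that add atoms: prenyl bromide (2), CC(C)=CCBr
Why: C-alkylation of a β-diketonate, where K2CO3 ionises the diketone C–H ahead of the chelated phenol and the soft carbon attacks the allylic bromide by SN2; the new stereocentre is racemic and becomes sp2 in step 8.

Step 8
Reactants: 16 1-[4,6-bis(allyloxy)-2-hydroxy-3,5-diprenylphenyl]-3-[2,4-bis(allyloxy)phenyl]-2-prenylpropane-1,3-dione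
Product: 18 5,7-bis(allyloxy)-2-[2,4-bis(allyloxy)phenyl]-3,6,8-triprenyl-4H-chromen-4-one, via cyclic hemiketal 17 (not isolated)
Conditions: NaOAc (2 equiv), AcOH, 100 °C, 2 h
Reagents that add atoms: none
Why: Cyclodehydration in which the free phenol adds to the aryl ketone and the hemiketal loses water through an oxocarbenium ion stabilised by the 2,4-dialkoxyphenyl group, so buffered acetic acid suffices and is too weak to protonate the prenyl alkenes.

Step 9
Reactants: 18 5,7-bis(allyloxy)-2-[2,4-bis(allyloxy)phenyl]-3,6,8-triprenyl-4H-chromen-4-one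
Product: 19 artelasticin
Conditions: Pd(PPh3)4 (10 mol %), morpholine (20 equiv), degassed THF, rt, 4 h; dilute citric acid work-up
Reagents that add atoms: none
Why: Tsuji–Trost-type deallylation in which Pd(0) ionises each aryl allyl ether to a π-allyl complex that morpholine captures, while the C-prenyl groups have no leaving group and are untouched; the target has no stereocentre to set.

## Compound list

1 | 2,4,6-trihydroxyacetophenone (phloroacetophenone) | CC(=O)c1c(O)cc(O)cc1O | starting material
2 | prenyl bromide (1-bromo-3-methylbut-2-ene) | CC(C)=CCBr | starting material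
3 | 1-[2,4,6-trihydroxy-3-prenylphenyl]ethanone (not isolated) | CC(=O)c1c(O)cc(O)c(CC=C(C)C)c1O | intermediate
4 | 1-[2,4,6-trihydroxy-3,5-diprenylphenyl]ethanone | CC(=O)c1c(O)c(CC=C(C)C)c(O)c(CC=C(C)C)c1O | intermediate
5 | allyl bromide (3-bromoprop-1-ene) | C=CCBr | starting material
6 | 1-[4-(allyloxy)-2,6-dihydroxy-3,5-diprenylphenyl]ethanone (not isolated) | CC(=O)c1c(O)c(CC=C(C)C)c(OCC=C)c(CC=C(C)C)c1O | intermediate
7 | 1-[4,6-bis(allyloxy)-2-hydroxy-3,5-diprenylphenyl]ethanone | CC(=O)c1c(O)c(CC=C(C)C)c(OCC=C)c(CC=C(C)C)c1OCC=C | intermediate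
8 | 2,4-dihydroxybenzoic acid | O=C(O)c1ccc(O)cc1O | starting material
9 | allyl 2,4-dihydroxybenzoate (not isolated) | C=CCOC(=O)c1ccc(O)cc1O | intermediate
10 | allyl 4-(allyloxy)-2-hydroxybenzoate (not isolated) | C=CCOC(=O)c1ccc(OCC=C)cc1O | intermediate
11 | allyl 2,4-bis(allyloxy)benzoate | C=CCOC(=O)c1ccc(OCC=C)cc1OCC=C | intermediate
12 | 2,4-bis(allyloxy)benzoic acid | O=C(O)c1ccc(OCC=C)cc1OCC=C | intermediate
13 | 2,4-bis(allyloxy)benzoyl chloride | O=C(Cl)c1ccc(OCC=C)cc1OCC=C | intermediate
14 | dilithium phenoxide-enolate of 7 (not isolated) | [Li+].[Li+].C=C([O-])c1c([O-])c(CC=C(C)C)c(OCC=C)c(CC=C(C)C)c1OCC=C | intermediate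
15 | 1-[4,6-bis(allyloxy)-2-hydroxy-3,5-diprenylphenyl]-3-[2,4-bis(allyloxy)phenyl]propane-1,3-dione | O=C(CC(=O)c1ccc(OCC=C)cc1OCC=C)c1c(O)c(CC=C(C)C)c(OCC=C)c(CC=C(C)C)c1OCC=C | intermediate
16 | 1-[4,6-bis(allyloxy)-2-hydroxy-3,5-diprenylphenyl]-3-[2,4-bis(allyloxy)phenyl]-2-prenylpropane-1,3-dione (racemic) | O=C(C(CC=C(C)C)C(=O)c1ccc(OCC=C)cc1OCC=C)c1c(O)c(CC=C(C)C)c(OCC=C)c(CC=C(C)C)c1OCC=C | intermediate
17 | 5,7-bis(allyloxy)-2-[2,4-bis(allyloxy)phenyl]-2-hydroxy-3,6,8-triprenylchroman-4-one (racemic diastereomer mixture, not isolated) | CC(C)=CCc1c(OCC=C)c(CC=C(C)C)c2OC(O)(c3ccc(OCC=C)cc3OCC=C)C(CC=C(C)C)C(=O)c2c1OCC=C | intermediate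
18 | 5,7-bis(allyloxy)-2-[2,4-bis(allyloxy)phenyl]-3,6,8-triprenyl-4H-chromen-4-one | CC(C)=CCc1c(OCC=C)c(CC=C(C)C)c2oc(-c3ccc(OCC=C)cc3OCC=C)c(CC=C(C)C)c(=O)c2c1OCC=C | intermediate
19 | artelasticin, 2-(2,4-dihydroxyphenyl)-5,7-dihydroxy-3,6,8-triprenyl-4H-chromen-4-one | CC(C)=CCc1c(O)c(CC=C(C)C)c2oc(-c3ccc(O)cc3O)c(CC=C(C)C)c(=O)c2c1O | target

## Step count and risks

Total steps: 9. Longest linear sequence: 7 (steps 3, 4, 5, 6, 7, 8, 9 from 8); the A-ring branch from 1 is 6 steps.

**Step 1 (double C-prenylation).** The alkylation is statistical: mono-, tri-, geminal and O-prenylated products compete, so the yield of 4 is modest. The fallback sets out from 2 and comes back to the route at 4, building the ring substitution one position at a time by directed ortho-metalation. Commercial phloroglucinol is protected with MOMCl/NaH in DMF to give 1,3,5-tris(methoxymethoxy)benzene F1. Lithiation between two MOM ethers (n-BuLi, THF, 0 °C) and quenching with 2 gives 1,3,5-tris(methoxymethoxy)-2-prenylbenzene F2. A second lithiation and quench with 2 gives 1,3,5-tris(methoxymethoxy)-2,4-diprenylbenzene F3. A third lithiation at the last ring position, quenched with N-methoxy-N-methylacetamide, gives 1-[2,4,6-tris(methoxymethoxy)-3,5-diprenylphenyl]ethanone F4. Brief HCl in MeOH at rt removes the three MOM groups and delivers 4.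

**Step 6 (crossed Claisen condensation).** The enolate sits on a hexasubstituted ring next to a lithium phenoxide, so O-aroylation or double acylation could erode the yield. The fallback sets out from 7 (with 13) and comes back at 15, making the same bond intramolecularly. The phenol of 7 is first aroylated with 13 (K2CO3, acetone, reflux) to give 2-acetyl-3,5-bis(allyloxy)-4,6-diprenylphenyl 2,4-bis(allyloxy)benzoate F5. KOtBu in THF at rt then triggers the Baker–Venkataraman 1,3-acyl shift, in which the ketone enolate attacks the neighbouring ester, to give 15.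

**Step 7 (C-prenylation of the diketone).** O-alkylation of the enol or of the free phenol, or double alkylation, may compete. The fallback sets out from 7 and comes back at 16, putting the prenyl group on the ketone before the diketone exists. The dianion of 7 (LDA 2.2 equiv, THF, −78 °C) is alkylated at the enolate carbon with 2 (1.0 equiv) to give 1-[4,6-bis(allyloxy)-2-hydroxy-3,5-diprenylphenyl]-5-methylhex-4-en-1-one F6. The enolate of F6 (LiHMDS 3.2 equiv, THF, −78 °C) is then acylated with 13, as in step 6, to give 16 directly.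

## Further compounds

F1 | step 1 | 1,3,5-tris(methoxymethoxy)benzene | COCOc1cc(OCOC)cc(OCOC)c1
F2 | step 1 | 1,3,5-tris(methoxymethoxy)-2-prenylbenzene | COCOc1cc(OCOC)c(CC=C(C)C)c(OCOC)c1
F3 | step 1 | 1,3,5-tris(methoxymethoxy)-2,4-diprenylbenzene | COCOc1cc(OCOC)c(CC=C(C)C)c(OCOC)c1CC=C(C)C
F4 | step 1 | 1-[2,4,6-tris(methoxymethoxy)-3,5-diprenylphenyl]ethanone | CC(=O)c1c(OCOC)c(CC=C(C)C)c(OCOC)c(CC=C(C)C)c1OCOC
F5 | step 6 | 2-acetyl-3,5-bis(allyloxy)-4,6-diprenylphenyl 2,4-bis(allyloxy)benzoate | CC(=O)c1c(OC(=O)c2ccc(OCC=C)cc2OCC=C)c(CC=C(C)C)c(OCC=C)c(CC=C(C)C)c1OCC=C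
F6 | step 7 | 1-[4,6-bis(allyloxy)-2-hydroxy-3,5-diprenylphenyl]-5-methylhex-4-en-1-one | CC(C)=CCCC(=O)c1c(O)c(CC=C(C)C)c(OCC=C)c(CC=C(C)C)c1OCC=C
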